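## Structural features

Gentiside A (15) is an achiral ester of 2,3-dihydroxybenzoic acid with a saturated, iso-branched C22 alcohol. The acyl part is a single benzene ring with the carboxyl carbon on ring C1 and phenolic hydroxyls on ring C2 and C3; it is joined to the chain through the acyl–oxygen bond at chain C1. The chain is unbranched from C1 to C19, and C20 is a methine that carries C21 and one further methyl group, so the terminus is an isopropyl group. There is no stereocentre, so no neighbouring stereocentres have to be related. The fragile parts are the free catechol, which air oxidises to the ortho-quinone (fastest in base) and which binds metal ions, and the aryl ester, which is open to hydrolysis, transesterification and organometallic attack. The real difficulty is supply and handling: a C22 primary alcohol with a remote iso-branch is not a commodity, the two ends of a symmetrical long-chain precursor must be told apart, and every intermediate is waxy and poorly soluble. The key step exploits the two identical methyl groups on chain C20 (C21 and the branch): such a carbon can come from an ester carbonyl that is methylated twice, and counting back nineteen methylenes places that carbonyl at one end of a C20 α,ω-difunctional chain whose other end becomes C1.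

## Logic of the disconnections

15 ⇒ 14. The two phenolic O–benzyl bonds are put back and two hydrogens are removed across chain C19–C20. Cutting here leaves the release of the air-sensitive catechol to the last operation and lets one reduction do two jobs. The gain is that every earlier intermediate is a stable, non-chelating benzyl ether. The forward step must saturate a trisubstituted alkene and cleave two aryl benzyl ethers without touching the aryl ester.

14 ⇒ 12 (through 13). Water is added back across C19–C20, which restores the C20–O bond. A tertiary hydroxyl at C20 is the footprint of carbonyl chemistry at that carbon, so this cut turns the branch point into a functional handle. The forward step must dehydrate a tertiary alcohol beside an aryl ester and two benzyl ethers. Proton loss towards a methyl group gives 13 first in part, and acid equilibration must drain it into 14, although the position of the double bond has no bearing on 15.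

12 ⇒ 8 + 11. The acyl–oxygen bond between the ring carboxyl carbon and chain O1 is cut. This divides the molecule into its aromatic and aliphatic halves, each made independently. The forward acylation must take the primary hydroxyl of 8 and leave the tertiary one. The phenols of the acid component must be masked so that carboxyl activation cannot lead to self-esterification.

11 ⇒ 9 (through 10). The two phenolic O–benzyl bonds and, transiently, a benzyl ester bond are cut. Benzyl is chosen because its removal coincides with the alkene hydrogenation. The forward step must alkylate the hydrogen-bonded C2 phenol completely and then cleave only the ester.

8 ⇒ 5 + 6 (through 7). The C20–C21 bond and the C20–methyl branch bond are cut together. Both methyl groups are identical, so they can come from two equivalents of 6 adding to one ester carbonyl. This reduces the branched C22 diol to a linear C20 hydroxy ester. The forward step must run past the ketone stage to completion and must tolerate the free hydroxyl, which it does by turning it into an inert alkoxide.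

5 ⇒ 4. The two C–H bonds at chain C1 are traded for the carboxyl oxidation level. The gain is that both chain ends now derive from one symmetrical C20 skeleton. The forward step must reduce a carboxylic acid and leave a methyl ester alone.

4 ⇒ 2 (through 3). One O–methyl bond is restored, so that the two chain ends become identical again. Passing through 2 makes the desymmetrisation a single, controllable half-hydrolysis. The forward step must hydrolyse one of two identical, remote ester groups and stop.

2 ⇒ 1. Both O–methyl bonds are cut, which leads back to the commercial symmetrical diacid. The forward step is a plain double esterification with no selectivity demand.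

## Other disconnections considered

Alternative 1: The cut runs through the benzene ring, at the ring C1–C6 and C2–C3 bonds (ring C1 carries the ester). Forward, furan A1 and the bromoalkynoate A2, the 3-bromopropiolate of the iso-alcohol A5, would combine in a thermal [4+2] cycloaddition to the racemic 7-oxanorbornadiene A3. Acid would then open the oxygen bridge and aromatise the ring to the bromophenol A4, in which the bridge oxygen has become the C3 hydroxyl. The bromine at C2 would finally be exchanged for hydroxyl.
- In favour: the cycloaddition is concerted and its regiochemistry is fixed by the alkyne substituents. The 2,3-dioxygenation pattern is built in from cheap A1.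
- Against: the ring with all three substituents is already available as 9, so ring synthesis solves a problem the target does not pose. The two bridgehead stereocentres of A3 are made only to be destroyed. The bridge must open at the bridgehead C–O bond next to the ester-bearing carbon, so that the oxygen stays beside the bromine-bearing carbon. The allyl cation formed that way carries its charge on the bromine-bearing and not on the ester-bearing carbon, so this direction is the electronically preferred one, but it is not assured. Replacing an aryl bromide flanked by an ester and a phenol needs basic, metal-catalysed hydroxylation that endangers the ester. A2 is a reactive, irritant haloalkyne.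
- Structure and mechanism: the chosen plan takes the complete aromatic part from 9 and spends its steps on the chain. This plan builds the ring by a pericyclic reaction and a cationic rearrangement and still needs the whole chain.
- Equal or better: this plan needs no phenol protecting groups and no final hydrogenolysis. Its key step forms two skeletal bonds in one operation, which equals the chosen key step.
- Step economy: A5 must still be made, which consumes the chain chemistry of the chosen route plus a separate deoxygenation. Four ring-building steps follow, against three steps after 8 in the chosen route.

Alternative 2: The cut is at chain bonds C11–C12 and C14–C15, leaving C12–C14 to come from propyne A6. Forward, A6 would be lithiated twice with an alkyllithium base. The more reactive propargylic carbon would be alkylated first by the silyl-protected ω-bromo ether A7 (C1–C11), and the remaining acetylide then by the iso-bromide A8 (C15–C21 with the branch), giving alkyne A9 in one flask. Desilylation, esterification with 11, and one hydrogenation that saturates the triple bond and removes the benzyl groups would finish the synthesis.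
- In favour: the plan is convergent, no symmetrical precursor has to be desymmetrised, and the iso-terminus arrives ready-made, so no tertiary alcohol has to be removed. The alkyne disappears in a hydrogenation that is needed anyway.
- Against: alkylating an acetylide anion with an unactivated primary bromide is slow without a strongly coordinating co-solvent and competes with elimination. The propargyl/allenyl dianion can alkylate at the wrong terminus or twice. Gaseous A6 and cryogenic organolithium handling are needed. A8 is a speciality reagent. Hydrocarbon-like by-products would be hard to separate from A9.
- Structure and mechanism: both plans treat the chain as the problem. This one assembles it from three pieces by two SN2 alkylations of carbanions. The chosen plan uses one C20 piece and two carbonyl additions, which are intrinsically faster and cleaner.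
- Equal or better: this plan forms two skeletal bonds in one flask, as the chosen key step does. If A7 and A8 are bought or made in one step each, it would reach 15 in about six steps against eight, so it is the better plan on step count. The chosen plan is preferred for the reliability of each operation and for using only commodity reagents.

Alternative 3: The cut is at the two phenolic C–O bonds on ring C2 and C3. Forward, benzoic acid A10 would be taken by Birch reduction to the diene acid A11 and esterified with A5 to the diene ester A12. OsO4-catalysed cis-dihydroxylation of one of its two equivalent alkenes, with an amine N-oxide as terminal oxidant, would give the racemic diol A13, the oxidant approaching the face opposite the ester. Oxidation of both carbinols to the 1,2-dione level would then let the ring tautomerise to the catechol of 15.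
- In favour: both oxygens enter in one operation, and their position next to the carboxyl-bearing carbon follows from where the alkenes of A12 lie. No phenol protection is needed.
- Against: 9 already contains these oxygens. A12 has a doubly allylic, ester-activated C1–H and is prone to conjugation or rearomatisation. The second alkene can also be dihydroxylated. The last step must oxidise a diol twice without glycol cleavage and without dehydrating A13, which would give a mono-phenol. Three stereocentres are set and erased in a flat, achiral target.
- Structure and mechanism: the chosen plan never alters the oxidation level of the ring. This plan reduces an arene, re-oxidises it in two stages and relies on facial selectivity that the target does not need.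
- Equal or better: the dihydroxylation is as dependable a transformation as the Grignard double addition, so the two key steps are equal in reliability. The absence of protecting groups is an advantage over the chosen plan.
- Step economy: this plan is clearly longer. A5 is still required, and four ring-adjusting steps are added to it.

Key step: step 4

Remarks on the chemistry (assumptions):
- The ω-hydroxyl of 5 is deliberately left unprotected. The bromomagnesium alkoxide formed by the first equivalent of 6 acts as protection in the flask, which saves two steps.
- Carboxylate and alkoxide salts that are only protonated in the aqueous work-up are treated as salt forms of the numbered neutral compounds. The barium half-ester salt 3 is numbered; it is collected as a crude filter cake and acidified at once without purification.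
- In step 7 the 1,1-disubstituted alkene 13 is an in-flask intermediate that acid converts into 14. A minor equilibrium share of 13 that stays with 14 is not removed, because hydrogenation takes both to the same isopropyl terminus.

Step 1
Reactants: 1 icosanedioic acid
Product: 2 dimethyl icosanedioate
Conditions: MeOH, H2SO4 (cat.), reflux
Reagents that add atoms: methanol, CO
Why: Fischer esterification driven by the large excess of methanol; both carboxyl groups react alike, and the neutral diester should crystallise on cooling, so the symmetrical compound is secured pure before the ends are differentiated.

Step 2
Reactants: 2 dimethyl icosanedioate
Product: 4 20-methoxy-20-oxoicosanoic acid (monomethyl icosanedioate), via barium bis(20-methoxy-20-oxoicosanoate) 3 (not isolated)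
Conditions: Ba(OH)2·8H2O (0.5 equiv), MeOH–THF, 40 °C; filter; then crude precipitate in Et2O, 2 M aq. HCl
Reagents that add atoms: barium hydroxide, [Ba+2].[OH-].[OH-]
Why: Half-saponification (ester hydrolysis by hydroxide with acyl–oxygen cleavage): one hydroxide per diester is offered and the barium salt 3 of the half-ester should leave the solution as it forms, which shields the second ester group; acidification frees 4 and unreacted 2 is recycled from the filtrate.

Step 3
Reactants: 4 20-methoxy-20-oxoicosanoic acid
Product: 5 methyl 20-hydroxyicosanoate
Conditions: BH3·SMe2 (1.3 equiv), THF, 0 °C to rt; MeOH quench, then aqueous work-up
Reagents that add atoms: none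
Why: Chemoselective borane reduction of a carboxylic acid beside an ester: the acid is converted into an acyloxyborane whose carbonyl is activated for hydride transfer, whereas the methyl ester is reduced much more slowly under these conditions.

Step 4
Reactants: 5 methyl 20-hydroxyicosanoate; 6 methylmagnesium bromide
Product: 8 20-methylhenicosane-1,20-diol, via 21-hydroxyhenicosan-2-one 7 (not isolated)
Conditions: MeMgBr (3 M in Et2O, 5 equiv), THF, 0 °C to 40 °C; sat. aq. NH4Cl
Reagents that add atoms: methylmagnesium bromide (compound 6), C[Mg]Br
Why: Double addition of a Grignard reagent to an ester, the standard way to a tertiary carbinol with two identical groups, is the closest known reaction type. The first equivalent of 6 removes the hydroxyl proton of 5 as methane, and the resulting bromomagnesium alkoxide is an in-flask protecting group that does not react further. A second equivalent adds to the ester carbonyl (the future C20); the tetrahedral magnesium hemiketal alkoxide expels methoxide and gives the methyl ketone 7, which forms the C20–C21 bond. Ketone 7 is a better electrophile than the ester it comes from, so a third equivalent should add at once and form the C20–methyl branch bond; aqueous NH4Cl then liberates diol 8. No ring is closed and no stereocentre is created, because C20 ends up with two identical methyl groups. The selectivity needed is completeness: the sequence must not stop at 7 and 7 must not be lost by enolisation, which the higher carbonyl reactivity of the ketone, the five-fold excess of the small reagent and gentle warming should secure. Chemoselectivity is not at stake, since the ester is the only electrophile in 5 once the hydroxyl is deprotonated.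

Step 5
Reactants: 9 2,3-dihydroxybenzoic acid
Product: 11 2,3-bis(benzyloxy)benzoic acid, via benzyl 2,3-bis(benzyloxy)benzoate 10 (not isolated)
Conditions: BnBr (3.5 equiv), K2CO3 (4 equiv), acetone, reflux; filter, evaporate; then NaOH, MeOH–H2O, reflux; then aq. HCl
Reagents that add atoms: benzyl bromide, BrCc1ccccc1; sodium hydroxide, [Na+].[OH-]
Why: Williamson ether synthesis on both phenoxides with concurrent O-alkylation of the carboxylate gives 10; saponification then cleaves only the benzyl ester, and acid–base extraction should separate 11 from the neutral benzyl by-products.

Step 6
Reactants: 8 20-methylhenicosane-1,20-diol; 11 2,3-bis(benzyloxy)benzoic acid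
Product: 12 20-hydroxy-20-methylhenicosyl 2,3-bis(benzyloxy)benzoate
Conditions: DCC (1.1 equiv), DMAP (0.1 equiv), CH2Cl2–THF, 0 °C to rt
Reagents that add atoms: none
Why: Steglich esterification: DMAP converts the O-acylisourea into an acylpyridinium ion that acylates the unhindered primary hydroxyl at C1, while the tertiary hydroxyl at C20 is too hindered to react under these conditions, so the diol needs no protecting group.

Step 7
Reactants: 12 20-hydroxy-20-methylhenicosyl 2,3-bis(benzyloxy)benzoate
Product: 14 20-methylhenicos-19-en-1-yl 2,3-bis(benzyloxy)benzoate, via 20-methylhenicos-20-en-1-yl 2,3-bis(benzyloxy)benzoate 13 (not isolated)
Conditions: p-TsOH·H2O (10 mol %), toluene, reflux, Dean–Stark trap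
Reagents that add atoms: none
Why: Acid-catalysed E1 dehydration: loss of water from the protonated tertiary carbinol gives the C20 cation, which loses a proton either from a methyl group (1,1-disubstituted alkene 13) or from C19 (14), and because 13 is reprotonated at its CH2 terminus to the same cation the material should drain under thermodynamic control into the more substituted Zaitsev alkene 14 while azeotropic removal of water prevents rehydration. The aryl ester and the aryl benzyl ethers should tolerate a catalytic sulfonic acid in a non-nucleophilic solvent, and a minor equilibrium share of 13 is of no consequence since it leads to the same saturated terminus.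

Step 8
Reactants: 14 20-methylhenicos-19-en-1-yl 2,3-bis(benzyloxy)benzoate
Product: 15 gentiside A (20-methylhenicosyl 2,3-dihydroxybenzoate)
Conditions: H2 (1–3 atm), 10% Pd/C, EtOAc–THF, rt; filtration under argon
Reagents that add atoms: none
Why: Heterogeneous catalytic hydrogenation saturates the trisubstituted C19–C20 alkene, and the same catalyst cleaves the two aryl benzyl ethers by hydrogenolysis, so the catechol is released only in the final, neutral step. The aryl ester and the arene should be inert to Pd/C under these conditions, and no stereocentre arises because C20 carries two identical methyl groups.

## Compound list

1 | icosanedioic acid | OC(=O)CCCCCCCCCCCCCCCCCCC(=O)O | starting material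
2 | dimethyl icosanedioate | COC(=O)CCCCCCCCCCCCCCCCCCC(=O)OC | intermediate
3 | barium bis(20-methoxy-20-oxoicosanoate) | [Ba+2].COC(=O)CCCCCCCCCCCCCCCCCCC(=O)[O-].COC(=O)CCCCCCCCCCCCCCCCCCC(=O)[O-] | intermediate
4 | 20-methoxy-20-oxoicosanoic acid (monomethyl icosanedioate) | COC(=O)CCCCCCCCCCCCCCCCCCC(=O)O | intermediate
5 | methyl 20-hydroxyicosanoate | COC(=O)CCCCCCCCCCCCCCCCCCCO | intermediate
6 | methylmagnesium bromide | C[Mg]Br | starting material
7 | 21-hydroxyhenicosan-2-one (present in the flask as its bromomagnesium alkoxide) | CC(=O)CCCCCCCCCCCCCCCCCCCO | intermediate
8 | 20-methylhenicosane-1,20-diol | CC(C)(O)CCCCCCCCCCCCCCCCCCCO | intermediate
9 | 2,3-dihydroxybenzoic acid | O=C(O)c1cccc(O)c1O | starting material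
10 | benzyl 2,3-bis(benzyloxy)benzoate | O=C(OCc1ccccc1)c1cccc(OCc2ccccc2)c1OCc1ccccc1 | intermediate
11 | 2,3-bis(benzyloxy)benzoic acid | O=C(O)c1cccc(OCc2ccccc2)c1OCc1ccccc1 | intermediate
12 | 20-hydroxy-20-methylhenicosyl 2,3-bis(benzyloxy)benzoate | CC(C)(O)CCCCCCCCCCCCCCCCCCCOC(=O)c1cccc(OCc2ccccc2)c1OCc1ccccc1 | intermediate
13 | 20-methylhenicos-20-en-1-yl 2,3-bis(benzyloxy)benzoate | C=C(C)CCCCCCCCCCCCCCCCCCCOC(=O)c1cccc(OCc2ccccc2)c1OCc1ccccc1 | intermediate
14 | 20-methylhenicos-19-en-1-yl 2,3-bis(benzyloxy)benzoate | CC(C)=CCCCCCCCCCCCCCCCCCCOC(=O)c1cccc(OCc2ccccc2)c1OCc1ccccc1 | intermediate
15 | gentiside A (20-methylhenicosyl 2,3-dihydroxybenzoate) | CC(C)CCCCCCCCCCCCCCCCCCCOC(=O)c1cccc(O)c1O | target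

## Step count and least certain steps

Total step count: 8. Longest linear sequence: 7 steps (1 → 2 → 4 → 5 → 8 → 12 → 14 → 15; steps 1–4 and 6–8). Step 5 is the one-step side branch to 11.

Step 4 (key step). The most likely failure is an incomplete sequence. The long-chain bromomagnesium alkoxide may aggregate or precipitate in the ether solvent and slow the additions. The basic reagent may also enolise the methyl ketone stage instead of adding to it, so that material is arrested one methyl short. Fallback, setting out from 5 and coming back at 8: the hydroxyl of 5 is silylated (TBSCl, imidazole, DMF) to methyl 20-[(tert-butyldimethylsilyl)oxy]icosanoate F1, which dissolves freely in THF. F1 is treated with the less basic organocerium reagent prepared from MeMgBr and anhydrous CeCl3 (THF, −78 to 0 °C), which should suppress enolisation, to give 21-[(tert-butyldimethylsilyl)oxy]-2-methylhenicosan-2-ol F2. Fluoride (TBAF, THF) then removes the silyl group and returns the route to 8.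

Step 2. The most likely failure is loss of mono-selectivity. The C20 diester is only sparingly soluble in methanol, so a co-solvent is needed, and that may keep the barium half-ester salt in solution long enough for the second ester to be hydrolysed. Alternatively, unreacted diester may co-precipitate. Fallback, setting out from 1 and 2 and coming back at 4: equimolar 1 and 2 are heated with catalytic H2SO4 and a little methanol in a high-boiling ether. This acid-catalysed acid–ester interchange (comproportionation) equilibrates them with the half-ester. Compound 4 is separated on silica, where diester, half-ester and diacid differ strongly in polarity, and recovered 1 and 2 are returned to the equilibration. No new compound is involved.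

Step 6. The most likely failure is slow acylation. Diol 8 is poorly soluble and the acid is ortho-substituted, so the O-acylisourea may rearrange to the unreactive N-acylurea before the alcohol is acylated. Fallback, setting out from 8 and 11 and coming back at 12: the roles are reversed in a Mitsunobu esterification (PPh3, diisopropyl azodicarboxylate, THF, 0 °C to rt). The primary hydroxyl of 8 is activated as an alkoxyphosphonium ion and displaced by the carboxylate of 11. The tertiary hydroxyl cannot enter this SN2 manifold, and no new compound is involved.

Step 7. The most likely failure is diversion of the tertiary cation. At reflux the elimination is reversible, so the cation is formed repeatedly and may alkylate an electron-rich benzyloxy-substituted ring or the solvent in a Friedel–Crafts reaction. Prolonged heating with acid may also strip the benzyl ether ortho to the ester. Fallback, setting out from 12 and coming back at 15: ionic hydrogenation (Et3SiH in excess, CF3CO2H, CH2Cl2, 0 °C) generates the cation once, at low temperature, and traps it irreversibly with hydride. This gives 20-methylhenicosyl 2,3-bis(benzyloxy)benzoate F3 directly, without an alkene stage. Hydrogenolysis of F3 (H2, Pd/C, as in step 8) then gives 15. A benzyl ether lost during the short acid exposure would only anticipate this deprotection, and the silane would reduce the benzyl cation to toluene.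

## Further compounds

F1 | step 4 | methyl 20-[(tert-butyldimethylsilyl)oxy]icosanoate | COC(=O)CCCCCCCCCCCCCCCCCCCO[Si](C)(C)C(C)(C)C
F2 | step 4 | 21-[(tert-butyldimethylsilyl)oxy]-2-methylhenicosan-2-ol | CC(C)(O)CCCCCCCCCCCCCCCCCCCO[Si](C)(C)C(C)(C)C
F0 | step 2 | none | none
F0 | step 6 | none | none
F3 | step 7 | 20-methylhenicosyl 2,3-bis(benzyloxy)benzoate | CC(C)CCCCCCCCCCCCCCCCCCCOC(=O)c1cccc(OCc2ccccc2)c1OCc1ccccc1
A1 | alternative 1 | furan | c1ccoc1
A2 | alternative 1 | 20-methylhenicosyl 3-bromopropiolate | CC(C)CCCCCCCCCCCCCCCCCCCOC(=O)C#CBr
A3 | alternative 1 | racemic 20-methylhenicosyl 3-bromo-7-oxabicyclo[2.2.1]hepta-2,5-diene-2-carboxylate (one enantiomer drawn) | CC(C)CCCCCCCCCCCCCCCCCCCOC(=O)C1=C(Br)[C@@H]2O[C@H]1C=C2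
A4 | alternative 1 | 20-methylhenicosyl 2-bromo-3-hydroxybenzoate | CC(C)CCCCCCCCCCCCCCCCCCCOC(=O)c1cccc(O)c1Br
A5 | alternative 1 | 20-methylhenicosan-1-ol | CC(C)CCCCCCCCCCCCCCCCCCCO
A6 | alternative 2 | propyne | CC#C
A7 | alternative 2 | (11-bromoundecyloxy)(tert-butyl)dimethylsilane | BrCCCCCCCCCCCO[Si](C)(C)C(C)(C)C
A8 | alternative 2 | 1-bromo-6-methylheptane | CC(C)CCCCCBr
A9 | alternative 2 | tert-butyldimethyl(20-methylhenicos-13-yn-1-yloxy)silane | CC(C)CCCCCC#CCCCCCCCCCCCCO[Si](C)(C)C(C)(C)C
A10 | alternative 3 | benzoic acid | O=C(O)c1ccccc1
A11 | alternative 3 | cyclohexa-2,5-diene-1-carboxylic acid | O=C(O)C1C=CCC=C1
A12 | alternative 3 | 20-methylhenicosyl cyclohexa-2,5-diene-1-carboxylate | CC(C)CCCCCCCCCCCCCCCCCCCOC(=O)C1C=CCC=C1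
A13 | alternative 3 | racemic 20-methylhenicosyl 2,3-dihydroxycyclohex-5-ene-1-carboxylate, hydroxyls cis to each other and trans to the ester (one enantiomer drawn) | CC(C)CCCCCCCCCCCCCCCCCCCOC(=O)[C@@H]1[C@@H](O)[C@@H](O)CC=C1
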